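**Plan**

1. Cembrane numbering is used: C-1 ring-fusion CH, C-2 CH2, C-3 CH–O, C-4 C(CH3)OH, C-7 CH–OOH, C-8(=C-19H2), C-11/C-12 epoxide, C-14 CH2 next to C-1, C-15 CH(CH3), C-16 lactone C=O.
2. Retrosynthesis: (a) C-7–OOH and C-8=C-19 by a singlet-oxygen ene reaction of a C-7=C-8 olefin; (b) the C-7–C-8 ring bond by Ni/Cr coupling, followed by reductive allylic transposition; (c) a temporary C-14 ketone; (d) both lactone C–C bonds, C-2–C-3 and C-1–C-15, cut together, leaving an α-acyloxy acid and a vinyl ketone.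
3. Forward: two fragments (steps 1–5 and 6–10), then the δ-lactone in one radical–polar annulation (step 11), deoxygenation, the 14-membered carbocycle (step 14), the E-olefin (step 15) and the hydroperoxide (step 16).
4. Stereochemistry: C-11/C-12 and C-4 from two Sharpless epoxidations; C-15 from (S)-2-chloropropanoyl chloride by SN2 inversion; C-3 and C-1 in the annulation (C-1 and C-15 stay correctable by equilibration to the all-equatorial lactone); C-7 in the ene reaction.
5. Enabling feature: the O–C-3 and C-16(=O)–C-15 atoms of the six-membered lactone ring. The ring oxygen stabilises a radical at C-3, the ester α-carbon C-15 carries a leaving group four atoms away, and C-1 is an enolate carbon while C-14 is a ketone, so a CH2=CH–C(=O) unit supplies C-2 and C-1 and closes the ring.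
6. A C-3 radical lies five atoms from the C-7=C-8 olefin (5-exo trap), so the annulation joins two olefin-free fragments before the carbocycle is closed.

Key step: step 11

Remark: the acetal carbon of the oxolane (later C-7) and C-7 of 23 are carried as epimer mixtures, because both centres are erased before step 16.

Step 1
Reactants: 1 6-methylhept-5-en-2-one
Product: 2 6-methylhepta-1,5-dien-2-yl trifluoromethanesulfonate
Conditions: LiN(iPr)2, THF, −78 °C; PhNTf2, −78 → 0 °C
Reagents that add atoms: N-phenylbis(trifluoromethanesulfonimide), O=S(=O)(N(c1ccccc1)S(=O)(=O)C(F)(F)F)C(F)(F)F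
Why: Kinetic deprotonation at the methyl group and O-sulfonylation of the lithium enolate should give the terminal enol triflate (regioselective enol triflate formation), which masks the ketone and later serves as the Ni/Cr coupling partner.

Step 2
Reactants: 2 6-methylhepta-1,5-dien-2-yl trifluoromethanesulfonate
Product: 3 (5E)-7-hydroxy-6-methylhepta-1,5-dien-2-yl trifluoromethanesulfonate
Conditions: SeO2 (cat.), t-BuOOH, salicylic acid (cat.), CH2Cl2, 25 °C
Reagents that add atoms: tert-butyl hydroperoxide, CC(C)(C)OO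
Why: SeO2-catalysed allylic oxidation (ene reaction then [2,3]-shift) should hydroxylate the (E)-methyl group of the only electron-rich trisubstituted olefin, the enol triflate olefin being too electron-poor to react.

Step 3
Reactants: 3 (5E)-7-hydroxy-6-methylhepta-1,5-dien-2-yl trifluoromethanesulfonate
Product: 4 4-[(2S,3S)-3-(hydroxymethyl)-3-methyloxiran-2-yl]but-1-en-2-yl trifluoromethanesulfonate
Conditions: Ti(OiPr)4 (cat.), L-(+)-diethyl tartrate (cat.), t-BuOOH, 4 Å MS, CH2Cl2, −20 °C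
Reagents that add atoms: tert-butyl hydroperoxide, CC(C)(C)OO
Why: Sharpless asymmetric epoxidation of the (E)-allylic alcohol with L-(+)-tartrate should deliver oxygen to the face that gives the (2S,3S)-epoxide, setting C-11 and C-12 under reagent control.

Step 4
Reactants: 4 4-[(2S,3S)-3-(hydroxymethyl)-3-methyloxiran-2-yl]but-1-en-2-yl trifluoromethanesulfonate; 5 methoxyallene
Product: 7 4-[(2S,3S)-3-(2-methoxybuta-2,3-dien-1-yl)-3-methyloxiran-2-yl]but-1-en-2-yl trifluoromethanesulfonate, via primary triflate 6 (not isolated)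
Conditions: Tf2O, 2,6-lutidine, CH2Cl2, −78 °C; then 5/n-BuLi (THF, −78 °C), −78 °C
Reagents that add atoms: none
Why: The primary alkyl triflate should be displaced at −78 °C by 1-lithio-1-methoxyallene, an acryloyl anion equivalent (SN2 alkylation of a lithiated alkoxyallene), faster than the epoxide or the enol triflate is attacked, and neither epoxide centre is touched.

Step 5
Reactants: 7 4-[(2S,3S)-3-(2-methoxybuta-2,3-dien-1-yl)-3-methyloxiran-2-yl]but-1-en-2-yl trifluoromethanesulfonate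
Product: 8 4-[(2S,3S)-3-methyl-3-(2-oxobut-3-en-1-yl)oxiran-2-yl]but-1-en-2-yl trifluoromethanesulfonate
Conditions: oxalic acid (cat.), THF/H2O, 0 °C; used at once
Reagents that add atoms: water, O
Why: Protonation of the alkoxyallene at its central carbon and hydration of the oxocarbenium ion (enol ether hydrolysis) should unveil the vinyl ketone under acid too weak to open the epoxide.

Step 6
Reactants: 9 geraniol
Product: 10 [(2S,3S)-3-methyl-3-(4-methylpent-3-en-1-yl)oxiran-2-yl]methanol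
Conditions: Ti(OiPr)4 (cat.), L-(+)-diethyl tartrate (cat.), t-BuOOH, 4 Å MS, CH2Cl2, −20 °C
Reagents that add atoms: tert-butyl hydroperoxide, CC(C)(C)OO
Why: Sharpless asymmetric epoxidation of the allylic alcohol only should set the tertiary C–O centre (later C-4) as S under reagent control.

Step 7
Reactants: 10 [(2S,3S)-3-methyl-3-(4-methylpent-3-en-1-yl)oxiran-2-yl]methanol
Product: 11 (2R,3S)-3,7-dimethyloct-6-ene-1,2,3-triol
Conditions: NaOH (0.5 M), t-BuOH/H2O, 75 °C
Reagents that add atoms: water, O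
Why: Payne rearrangement to the terminal epoxide and its opening by hydroxide at C-1 should give the triol with the tertiary centre keeping its oxygen and configuration (the inverted secondary centre is erased in step 11).

Step 8
Reactants: 11 (2R,3S)-3,7-dimethyloct-6-ene-1,2,3-triol
Product: 12 (2S,3S)-2,3-dihydroxy-3,7-dimethyloct-6-enoic acid
Conditions: Pt/C, O2, NaHCO3, H2O/1,4-dioxane, 60 °C; then HCl (aq)
Reagents that add atoms: water, O
Why: Platinum-catalysed aerobic oxidation (Heyns oxidation) should take the primary hydroxyl to the acid and leave the secondary and tertiary hydroxyls and the olefin alone.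

Step 9
Reactants: 12 (2S,3S)-2,3-dihydroxy-3,7-dimethyloct-6-enoic acid; 13 (2S)-2-chloropropanoyl chloride
Product: 15 (2S,3S)-2-[(2S)-2-chloropropanoyloxy]-3-hydroxy-3,7-dimethyloct-6-enoic acid, via mixed anhydride 14 (not isolated)
Conditions: 13 (2.2 equiv), pyridine, CH2Cl2, −20 °C; then H2O/THF, 0 °C
Reagents that add atoms: none
Why: The secondary hydroxyl should be acylated while the tertiary one is inert (esterification with an acid chloride), and the mixed anhydride formed at the carboxyl group is hydrolysed on aqueous work-up.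

Step 10
Reactants: 15 (2S,3S)-2-[(2S)-2-chloropropanoyloxy]-3-hydroxy-3,7-dimethyloct-6-enoic acid
Product: 17 (2S)-2-[(2S)-2-chloropropanoyloxy]-2-[(2S)-5-methoxy-2-methyloxolan-2-yl]acetic acid (both acetal epimers), via aldehyde 16 (not isolated)
Conditions: O3, CH2Cl2/MeOH, −78 °C; Me2S; then TsOH (cat.), 25 °C
Reagents that add atoms: methanol, CO
Why: Ozonolysis removes the olefin that a C-3 radical would attack 5-exo, and the aldehyde should be trapped by the tertiary hydroxyl and methanol as a five-membered cyclic acetal that masks both C-7 and the C-4 hydroxyl.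

Step 11
Reactants: 17 (2S)-2-[(2S)-2-chloropropanoyloxy]-2-[(2S)-5-methoxy-2-methyloxolan-2-yl]acetic acid; 8 4-[(2S,3S)-3-methyl-3-(2-oxobut-3-en-1-yl)oxiran-2-yl]but-1-en-2-yl trifluoromethanesulfonate
Product: 19 4-[(2S,3S)-3-methyl-3-{2-[(3S,4R,6R)-6-[(2S)-5-methoxy-2-methyloxolan-2-yl]-3-methyl-2-oxooxan-4-yl]-2-oxoethyl}oxiran-2-yl]but-1-en-2-yl trifluoromethanesulfonate, via caesium enolate 18 (not isolated)
Conditions: Cs2CO3 (0.5 equiv), 4 Å MS, DMF; 8 (1.3 equiv), Ir[dF(CF3)ppy]2(dtbbpy)PF6 (1 mol %), blue LEDs, 20 °C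
Reagents that add atoms: none
Why: Proposed new method: the photoexcited trivalent iridium complex oxidises the caesium carboxylate of 17, loss of CO2 leaves the nucleophilic α-acyloxy radical at C-3, this adds to the CH2 terminus (C-2) of vinyl ketone 8 (Giese addition), and the divalent iridium complex reduces the α-keto radical to caesium enolate 18, whose C-1 carbon displaces chloride from the ester α-carbon C-15. The closest known reaction type is the photoredox decarboxylative radical addition–polar cyclisation cascade used for cyclopropanes; new here are the leaving group on the radical partner and the six-membered lactone. The δ-lactone ring closes 6-exo-tet through a chair-like transition state. C-15 comes from (S)-2-chloropropanoyl chloride by SN2 inversion, C-1 is set by the equatorial preference in that chair (both remain epimerisable toward the all-equatorial lactone), and C-3 is set in the radical addition, expected anti to the oxolane oxygen on C-4 (Felkin–Anh-type approach) but not secured by precedent. The step needs addition to the enone before any other radical pathway and C-alkylation before protonation: acid 17 holds no olefin within reach of the C-3 radical, the enol triflate is not a radical acceptor, the chloride is not reduced by the divalent iridium complex, and the half equivalent of Cs2CO3 with molecular sieves leaves no proton source.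

Step 12
Reactants: 19 4-[(2S,3S)-3-methyl-3-{2-[(3S,4R,6R)-6-[(2S)-5-methoxy-2-methyloxolan-2-yl]-3-methyl-2-oxooxan-4-yl]-2-oxoethyl}oxiran-2-yl]but-1-en-2-yl trifluoromethanesulfonate
Product: 21 4-[(2S,3S)-3-methyl-3-{2-[(3S,4R,6R)-6-[(2S)-5-methoxy-2-methyloxolan-2-yl]-3-methyl-2-oxooxan-4-yl]ethyl}oxiran-2-yl]but-1-en-2-yl trifluoromethanesulfonate, via tosylhydrazone 20 (not isolated)
Conditions: TsNHNH2, THF, 40 °C; then catecholborane, CHCl3, 0 °C; NaOAc·3H2O, 60 °C
Reagents that add atoms: none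
Why: Tosylhydrazone formation and catecholborane reduction (hydride addition, sulfinate loss, diazene decomposition) should turn the temporary C-14 ketone into CH2 without base, sparing lactone, epoxide and enol triflate.

Step 13
Reactants: 21 4-[(2S,3S)-3-methyl-3-{2-[(3S,4R,6R)-6-[(2S)-5-methoxy-2-methyloxolan-2-yl]-3-methyl-2-oxooxan-4-yl]ethyl}oxiran-2-yl]but-1-en-2-yl trifluoromethanesulfonate
Product: 22 4-[(2S,3S)-3-{2-[(3S,4R,6R)-6-[(2S)-5-hydroxy-2-methyloxolan-2-yl]-3-methyl-2-oxooxan-4-yl]ethyl}-3-methyloxiran-2-yl]but-1-en-2-yl trifluoromethanesulfonate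
Conditions: pyridinium p-toluenesulfonate (cat.), acetone/H2O, 40 °C
Reagents that add atoms: water, O
Why: Mild hydrolysis of the cyclic methyl acetal should give the lactol, the masked C-7 aldehyde, under conditions that spare the trisubstituted epoxide and the enol triflate.

Step 14
Reactants: 22 4-[(2S,3S)-3-{2-[(3S,4R,6R)-6-[(2S)-5-hydroxy-2-methyloxolan-2-yl]-3-methyl-2-oxooxan-4-yl]ethyl}-3-methyloxiran-2-yl]but-1-en-2-yl trifluoromethanesulfonate
Product: 23 (1R,3R,4S,11S,12S,15S)-11,12-epoxy-4,7-dihydroxycembr-8(19)-en-16,3-olide (both C-7 epimers)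
Conditions: CrCl2, NiCl2 (cat.), DMSO/THF, 25 °C, 0.002 M
Reagents that add atoms: none
Why: In the Nozaki–Hiyama–Kishi reaction zerovalent nickel inserts into the enol triflate, the alkenyl group passes to trivalent chromium and adds to the open aldehyde form of the lactol, which should close the 14-membered ring at C-7–C-8 chemoselectively under high dilution.

Step 15
Reactants: 23 (1R,3R,4S,11S,12S,15S)-11,12-epoxy-4,7-dihydroxycembr-8(19)-en-16,3-olide
Product: 26 (1R,3R,4S,7E,11S,12S,15S)-11,12-epoxy-4-hydroxycembr-7-en-16,3-olide, via sulfonylhydrazine 24 (not isolated), via allylic diazene 25 (not isolated)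
Conditions: PPh3, diethyl azodicarboxylate, 2-nitrobenzenesulfonylhydrazide, THF, −30 → 23 °C
Reagents that add atoms: none
Why: Mitsunobu displacement of the allylic hydroxyl, loss of sulfinic acid and retro-ene loss of N2 from the allylic diazene (reductive 1,3-transposition) should move the double bond to C-7=C-8 and create the C-19 methyl group, the E geometry following from the transition state that keeps the C-6 and C-9 ring arms apart.

Step 16
Reactants: 26 (1R,3R,4S,7E,11S,12S,15S)-11,12-epoxy-4-hydroxycembr-7-en-16,3-olide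
Product: 27 (1R,3R,4S,7R,11S,12S,15S)-11,12-epoxy-7-hydroperoxy-4-hydroxycembr-8(19)-en-16,3-olide
Conditions: O2, tetraphenylporphyrin (cat.), visible light, CH2Cl2, −20 °C
Reagents that add atoms: dioxygen, O=O
Why: In the Schenck ene reaction singlet oxygen should attack the only electron-rich olefin, take hydrogen from C-19 on the more substituted side and form the C-7–O bond on the exposed face of the macrocycle, which is expected, but not assured, to give 7R.

**Compound list**

1 | 6-methylhept-5-en-2-one | CC(=O)CCC=C(C)C | starting material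
2 | 6-methylhepta-1,5-dien-2-yl trifluoromethanesulfonate | C=C(OS(=O)(=O)C(F)(F)F)CCC=C(C)C | intermediate
3 | (5E)-7-hydroxy-6-methylhepta-1,5-dien-2-yl trifluoromethanesulfonate | C=C(OS(=O)(=O)C(F)(F)F)CC/C=C(\C)CO | intermediate
4 | 4-[(2S,3S)-3-(hydroxymethyl)-3-methyloxiran-2-yl]but-1-en-2-yl trifluoromethanesulfonate | C=C(OS(=O)(=O)C(F)(F)F)CC[C@@H]1O[C@@]1(C)CO | intermediate
5 | methoxyallene (1-methoxypropa-1,2-diene) | COC=C=C | starting material
6 | 4-[(2S,3S)-3-methyl-3-(trifluoromethanesulfonyloxymethyl)oxiran-2-yl]but-1-en-2-yl trifluoromethanesulfonate | C=C(OS(=O)(=O)C(F)(F)F)CC[C@@H]1O[C@@]1(C)COS(=O)(=O)C(F)(F)F | intermediate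
7 | 4-[(2S,3S)-3-(2-methoxybuta-2,3-dien-1-yl)-3-methyloxiran-2-yl]but-1-en-2-yl trifluoromethanesulfonate | C=C(OS(=O)(=O)C(F)(F)F)CC[C@@H]1O[C@@]1(C)CC(OC)=C=C | intermediate
8 | 4-[(2S,3S)-3-methyl-3-(2-oxobut-3-en-1-yl)oxiran-2-yl]but-1-en-2-yl trifluoromethanesulfonate | C=C(OS(=O)(=O)C(F)(F)F)CC[C@@H]1O[C@@]1(C)CC(=O)C=C | intermediate
9 | geraniol [(2E)-3,7-dimethylocta-2,6-dien-1-ol] | CC(C)=CCC/C(C)=C/CO | starting material
10 | [(2S,3S)-3-methyl-3-(4-methylpent-3-en-1-yl)oxiran-2-yl]methanol | OC[C@@H]1O[C@@]1(C)CCC=C(C)C | intermediate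
11 | (2R,3S)-3,7-dimethyloct-6-ene-1,2,3-triol | OC[C@@H](O)[C@@](C)(O)CCC=C(C)C | intermediate
12 | (2S,3S)-2,3-dihydroxy-3,7-dimethyloct-6-enoic acid | OC(=O)[C@@H](O)[C@@](C)(O)CCC=C(C)C | intermediate
13 | (2S)-2-chloropropanoyl chloride | C[C@H](Cl)C(Cl)=O | starting material
14 | mixed anhydride of 15 with (2S)-2-chloropropanoic acid | C[C@H](Cl)C(=O)OC(=O)[C@@H](OC(=O)[C@H](C)Cl)[C@@](C)(O)CCC=C(C)C | intermediate
15 | (2S,3S)-2-[(2S)-2-chloropropanoyloxy]-3-hydroxy-3,7-dimethyloct-6-enoic acid | OC(=O)[C@@H](OC(=O)[C@H](C)Cl)[C@@](C)(O)CCC=C(C)C | intermediate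
16 | (2S,3S)-2-[(2S)-2-chloropropanoyloxy]-3-hydroxy-3-methyl-6-oxohexanoic acid | OC(=O)[C@@H](OC(=O)[C@H](C)Cl)[C@@](C)(O)CCC=O | intermediate
17 | (2S)-2-[(2S)-2-chloropropanoyloxy]-2-[(2S)-5-methoxy-2-methyloxolan-2-yl]acetic acid (both acetal epimers) | OC(=O)[C@@H](OC(=O)[C@H](C)Cl)[C@@](C)(O1)CCC1OC | intermediate
18 | caesium C-1/C-14 enolate of the open-chain adduct of 17 (after loss of CO2) and 8 | C=C(OS(=O)(=O)C(F)(F)F)CC[C@@H]1O[C@@]1(C)CC([O-])=CC[C@@H](OC(=O)[C@H](C)Cl)[C@@](C)(O1)CCC1OC.[Cs+] | intermediate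
19 | 4-[(2S,3S)-3-methyl-3-{2-[(3S,4R,6R)-6-[(2S)-5-methoxy-2-methyloxolan-2-yl]-3-methyl-2-oxooxan-4-yl]-2-oxoethyl}oxiran-2-yl]but-1-en-2-yl trifluoromethanesulfonate | C=C(OS(=O)(=O)C(F)(F)F)CC[C@@H]1O[C@@]1(C)CC(=O)[C@@H]2C[C@@H](OC(=O)[C@H]2C)[C@@](C)(O1)CCC1OC | intermediate
20 | 4-methylbenzenesulfonylhydrazone of 19 at the side-chain ketone | C=C(OS(=O)(=O)C(F)(F)F)CC[C@@H]1O[C@@]1(C)CC(=NNS(=O)(=O)c1ccc(C)cc1)[C@@H]2C[C@@H](OC(=O)[C@H]2C)[C@@](C)(O1)CCC1OC | intermediate
21 | 4-[(2S,3S)-3-methyl-3-{2-[(3S,4R,6R)-6-[(2S)-5-methoxy-2-methyloxolan-2-yl]-3-methyl-2-oxooxan-4-yl]ethyl}oxiran-2-yl]but-1-en-2-yl trifluoromethanesulfonate | C=C(OS(=O)(=O)C(F)(F)F)CC[C@@H]1O[C@@]1(C)CC[C@@H]2C[C@@H](OC(=O)[C@H]2C)[C@@](C)(O1)CCC1OC | intermediate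
22 | 4-[(2S,3S)-3-{2-[(3S,4R,6R)-6-[(2S)-5-hydroxy-2-methyloxolan-2-yl]-3-methyl-2-oxooxan-4-yl]ethyl}-3-methyloxiran-2-yl]but-1-en-2-yl trifluoromethanesulfonate | C=C(OS(=O)(=O)C(F)(F)F)CC[C@@H]1O[C@@]1(C)CC[C@@H]2C[C@@H](OC(=O)[C@H]2C)[C@@](C)(O1)CCC1O | intermediate
23 | (1R,3R,4S,11S,12S,15S)-11,12-epoxy-4,7-dihydroxycembr-8(19)-en-16,3-olide (both C-7 epimers) | C=C1CC[C@@H]2O[C@@]2(C)CC[C@@H]2C[C@@H](OC(=O)[C@H]2C)[C@@](C)(O)CCC1O | intermediate
24 | 7-deoxy-7-[1-(2-nitrobenzenesulfonyl)hydrazin-1-yl] derivative of 23 | C=C1CC[C@@H]2O[C@@]2(C)CC[C@@H]2C[C@@H](OC(=O)[C@H]2C)[C@@](C)(O)CCC1N(N)S(=O)(=O)c1ccccc1[N+](=O)[O-] | intermediate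
25 | 7-deoxy-7-diazenyl derivative of 23 | C=C1CC[C@@H]2O[C@@]2(C)CC[C@@H]2C[C@@H](OC(=O)[C@H]2C)[C@@](C)(O)CCC1N=N | intermediate
26 | (1R,3R,4S,7E,11S,12S,15S)-11,12-epoxy-4-hydroxycembr-7-en-16,3-olide | C1/C=C(\C)CC[C@@H]2O[C@@]2(C)CC[C@@H]2C[C@@H](OC(=O)[C@H]2C)[C@@](C)(O)C1 | intermediate
27 | (1R,3R,4S,7R,11S,12S,15S)-11,12-epoxy-7-hydroperoxy-4-hydroxycembr-8(19)-en-16,3-olide | C=C1CC[C@@H]2O[C@@]2(C)CC[C@@H]2C[C@@H](OC(=O)[C@H]2C)[C@@](C)(O)CC[C@H]1OO | target

**Step count and risks**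

Total steps: 16. Longest linear sequence: 11 steps (steps 1–5 or 6–10, then 11–16).

Steps most likely to fail:

1. Step 11 (Proposed new method). The enolate may be protonated before it alkylates, because the ester must first reach its s-cis form. The caesium carboxylate may displace the α-chloride itself and close a dioxanedione ring. The radical addition may show poor facial selectivity at C-3. The enolate may equilibrate toward C-13 and open the epoxide. Fallback with known reactions, from 4 and 11 back to 21: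
   - Triflate 6, made from 4 as in step 4, is alkylated with the lithium enolate of acetone (LiN(iPr)2, THF, −78 °C) to give 4-[(2S,3S)-3-methyl-3-(3-oxobutyl)oxiran-2-yl]but-1-en-2-yl trifluoromethanesulfonate F1.
   - Triol 11 is ozonised in CH2Cl2/MeOH with Me2S and TsOH work-up to (1R)-1-[(2S)-5-methoxy-2-methyloxolan-2-yl]ethane-1,2-diol F2, and NaIO4 cleaves this to (2S)-5-methoxy-2-methyloxolane-2-carbaldehyde F3.
   - The Ipc2BCl/Et3N boron enolate of F1 adds to F3 in a reagent-controlled aldol reaction to give the (5R)-5-hydroxy-3-oxopentyl ketol F4.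
   - Acylation with 2-(diethoxyphosphoryl)acetic acid (DCC, DMAP) gives the phosphonoacetate F5.
   - Intramolecular Horner–Wadsworth–Emmons reaction (LiCl, iPr2NEt, MeCN) gives the 5,6-dihydro-2H-pyran-2-one F6.
   - Conjugate reduction with [CuH(PPh3)]6, hydride entering anti to the C-3 substituent, gives the 3-unsubstituted oxan-2-one F7.
   - LiN(iPr)2 then MeI methylates C-15 trans to the C-1 side chain and returns 21.

2. Step 14. The lactol may supply too little open aldehyde, so that protonation of the alkenylchromium species or intermolecular coupling outruns ring closure. Fallback, from 22 to 26: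
   - NaBH4 (MeOH, 0 °C) reduces the lactol to the (2S)-2,5-dihydroxypentan-2-yl diol F8.
   - TESOTf/2,6-lutidine gives the bis(triethylsilyl) ether F9.
   - Swern oxidation converts the primary silyl ether directly into the 5-oxo-2-(triethylsilyloxy)pentan-2-yl aldehyde F10.
   - CrCl2/NiCl2 ring closure as in step 14 gives the 4-O-triethylsilyl ether of 23 F11.
   - The transposition of step 15 gives the 4-O-triethylsilyl ether of 26 F12, and Bu4NF returns 26.

3. Step 16. Hydrogen abstraction from C-6 instead of C-19 would give the tertiary C-8 hydroperoxide, and attack on the wrong olefin face would give the 7S epimer. Fallback, from 23 to 27: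
   - Dess–Martin periodinane oxidises both C-7 epimers of 23 to the 7-oxo enone F13.
   - Corey–Bakshi–Shibata reduction gives the (7S)-alcohol F14.
   - MsCl/Et3N at −40 °C gives the 7-methanesulfonate F15.
   - SN2 displacement with 2-methoxypropan-2-yl hydroperoxide/CsOH in DMF gives the (7R)-perketal F16 with inversion, and aqueous acetic acid releases 27.

Further compounds
F1 | step 11 | 4-[(2S,3S)-3-methyl-3-(3-oxobutyl)oxiran-2-yl]but-1-en-2-yl trifluoromethanesulfonate | C=C(OS(=O)(=O)C(F)(F)F)CC[C@@H]1O[C@@]1(C)CCC(C)=O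
F2 | step 11 | (1R)-1-[(2S)-5-methoxy-2-methyloxolan-2-yl]ethane-1,2-diol | OC[C@@H](O)[C@@](C)(O1)CCC1OC
F3 | step 11 | (2S)-5-methoxy-2-methyloxolane-2-carbaldehyde | O=C[C@@](C)(O1)CCC1OC
F4 | step 11 | 4-[(2S,3S)-3-{(5R)-5-hydroxy-5-[(2S)-5-methoxy-2-methyloxolan-2-yl]-3-oxopentyl}-3-methyloxiran-2-yl]but-1-en-2-yl trifluoromethanesulfonate | C=C(OS(=O)(=O)C(F)(F)F)CC[C@@H]1O[C@@]1(C)CCC(=O)C[C@@H](O)[C@@](C)(O1)CCC1OC
F5 | step 11 | 2-(diethoxyphosphoryl)acetate ester of F4 | C=C(OS(=O)(=O)C(F)(F)F)CC[C@@H]1O[C@@]1(C)CCC(=O)C[C@@H](OC(=O)CP(=O)(OCC)OCC)[C@@](C)(O1)CCC1OC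
F6 | step 11 | 4-[(2S,3S)-3-methyl-3-{2-[(6R)-6-[(2S)-5-methoxy-2-methyloxolan-2-yl]-2-oxo-5,6-dihydro-2H-pyran-4-yl]ethyl}oxiran-2-yl]but-1-en-2-yl trifluoromethanesulfonate | C=C(OS(=O)(=O)C(F)(F)F)CC[C@@H]1O[C@@]1(C)CCC2=CC(=O)O[C@H](C2)[C@@](C)(O1)CCC1OC
F7 | step 11 | 4-[(2S,3S)-3-methyl-3-{2-[(4R,6R)-6-[(2S)-5-methoxy-2-methyloxolan-2-yl]-2-oxooxan-4-yl]ethyl}oxiran-2-yl]but-1-en-2-yl trifluoromethanesulfonate | C=C(OS(=O)(=O)C(F)(F)F)CC[C@@H]1O[C@@]1(C)CC[C@@H]2C[C@@H](OC(=O)C2)[C@@](C)(O1)CCC1OC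
F8 | step 14 | 4-[(2S,3S)-3-{2-[(3S,4R,6R)-6-[(2S)-2,5-dihydroxypentan-2-yl]-3-methyl-2-oxooxan-4-yl]ethyl}-3-methyloxiran-2-yl]but-1-en-2-yl trifluoromethanesulfonate | C=C(OS(=O)(=O)C(F)(F)F)CC[C@@H]1O[C@@]1(C)CC[C@@H]2C[C@@H](OC(=O)[C@H]2C)[C@@](C)(O)CCCO
F9 | step 14 | bis(triethylsilyl) ether of F8 | C=C(OS(=O)(=O)C(F)(F)F)CC[C@@H]1O[C@@]1(C)CC[C@@H]2C[C@@H](OC(=O)[C@H]2C)[C@@](C)(O[Si](CC)(CC)CC)CCCO[Si](CC)(CC)CC
F10 | step 14 | 4-[(2S,3S)-3-methyl-3-{2-[(3S,4R,6R)-3-methyl-2-oxo-6-[(2S)-5-oxo-2-(triethylsilyloxy)pentan-2-yl]oxan-4-yl]ethyl}oxiran-2-yl]but-1-en-2-yl trifluoromethanesulfonate | C=C(OS(=O)(=O)C(F)(F)F)CC[C@@H]1O[C@@]1(C)CC[C@@H]2C[C@@H](OC(=O)[C@H]2C)[C@@](C)(O[Si](CC)(CC)CC)CCC=O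
F11 | step 14 | 4-O-triethylsilyl ether of 23 | C=C1CC[C@@H]2O[C@@]2(C)CC[C@@H]2C[C@@H](OC(=O)[C@H]2C)[C@@](C)(O[Si](CC)(CC)CC)CCC1O
F12 | step 14 | 4-O-triethylsilyl ether of 26 | C1/C=C(\C)CC[C@@H]2O[C@@]2(C)CC[C@@H]2C[C@@H](OC(=O)[C@H]2C)[C@@](C)(O[Si](CC)(CC)CC)C1
F13 | step 16 | (1R,3R,4S,11S,12S,15S)-11,12-epoxy-4-hydroxy-7-oxocembr-8(19)-en-16,3-olide | C=C1CC[C@@H]2O[C@@]2(C)CC[C@@H]2C[C@@H](OC(=O)[C@H]2C)[C@@](C)(O)CCC1=O
F14 | step 16 | (1R,3R,4S,7S,11S,12S,15S)-11,12-epoxy-4,7-dihydroxycembr-8(19)-en-16,3-olide | C=C1CC[C@@H]2O[C@@]2(C)CC[C@@H]2C[C@@H](OC(=O)[C@H]2C)[C@@](C)(O)CC[C@@H]1O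
F15 | step 16 | 7-methanesulfonate of F14 | C=C1CC[C@@H]2O[C@@]2(C)CC[C@@H]2C[C@@H](OC(=O)[C@H]2C)[C@@](C)(O)CC[C@@H]1OS(C)(=O)=O
F16 | step 16 | (1R,3R,4S,7R,11S,12S,15S)-11,12-epoxy-4-hydroxy-7-(2-methoxypropan-2-ylperoxy)cembr-8(19)-en-16,3-olide | C=C1CC[C@@H]2O[C@@]2(C)CC[C@@H]2C[C@@H](OC(=O)[C@H]2C)[C@@](C)(O)CC[C@H]1OOC(C)(C)OC
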